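The top flavan unit is built de novo: its pyran ring C is closed at C3–C4 by an amine-catalysed domino oxa-Michael/aldol condensation. A phloroglucinol-derived salicylaldehyde supplies ring A, O1 and C4; a cinnamaldehyde supplies C2, C3 and ring B. The step exploits the ortho relationship of O1 and benzylic C4 on ring A and sets C2. The enal formyl carbon, absent from the target, turns C3 into an enamine nucleophile and is later excised by Baeyer–Villiger oxidation, leaving the C3 oxygen. The precursor is an open-chain aryl ether dialdehyde. The resulting epicatechin electrophile is joined C4→C8 to a 4-thio middle unit, whose sulfide is finally exchanged for the all-cis lower flavan-4-ol.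

Key step: step 3

Remark: (+)-epicatechin, the (2S,3S) enantiomer, is taken as a purchasable compound; in step 9 nucleophile 12 is used in excess and the surplus is recovered.

Step 1
Reactants: 1 2,4,6-trihydroxybenzaldehyde
Product: 2 4,6-bis(benzyloxy)-2-hydroxybenzaldehyde
Conditions: BnBr (2.05 equiv), K2CO3, DMF, 0 °C → rt
Reagents that add atoms: benzyl bromide, BrCc1ccccc1
Why: Williamson etherification in which the 4-OH and one ortho OH react while the remaining ortho hydroxyl, locked in a hydrogen bond to the formyl group, stays free for the later oxa-Michael step.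

Step 2
Reactants: 3 3,4-bis(benzyloxy)benzaldehyde
Product: 4 (E)-3-[3,4-bis(benzyloxy)phenyl]prop-2-enal
Conditions: Ph3P=CHCHO, toluene, 80 °C
Reagents that add atoms: (triphenylphosphoranylidene)acetaldehyde, O=CC=P(c1ccccc1)(c1ccccc1)c1ccccc1
Why: Wittig olefination with the stabilised formylmethylene ylide gives the (E)-enal by two-carbon homologation of the aryl aldehyde.

Step 3
Reactants: 2 4,6-bis(benzyloxy)-2-hydroxybenzaldehyde; 4 (E)-3-[3,4-bis(benzyloxy)phenyl]prop-2-enal
Product: 6 (R)-5,7-bis(benzyloxy)-2-[3,4-bis(benzyloxy)phenyl]-2H-chromene-3-carbaldehyde, via oxa-Michael adduct 5 (not isolated)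
Conditions: (S)-2-[diphenyl(trimethylsilyloxy)methyl]pyrrolidine (20 mol %), 2-nitrobenzoic acid (20 mol %), 4 Å MS, toluene, rt
Reagents that add atoms: none
Why: The secondary amine condenses with enal 4 to an (E)-iminium ion, the single free phenol of 2 adds to its β-carbon (oxa-Michael) on the face opposite the diphenyl(silyloxy)methyl group, and the resulting enamine of 5 attacks the ortho formyl carbon through C3 (intramolecular aldol), after which dehydration and hydrolysis release 6 and the catalyst. The closest known reaction type is the organocatalytic asymmetric domino oxa-Michael/aldol condensation of salicylaldehydes with cinnamaldehydes to 2-aryl-2H-chromene-3-carbaldehydes. Ring C closes by a 6-(enolexo)-exo-trig aldol in which the C3–C4 bond is the ring-closing bond. The only new stereocentre, C2, is set by the catalyst: the (S)-configured pyrrolidine shields one face of the s-trans iminium ion, which should lead to the (R)-chromene (the enantiomeric catalyst would give the mirror image). The step needs enantioselectivity despite a reversible oxa-Michael addition, and this is secured because the ortho formyl group traps the enamine in a six-membered aldol and the dehydration to the donor-stabilised chromene is irreversible. Chemoselectivity rests on 2 having one free phenol and a non-enolisable aldehyde, so that only 4 can form the iminium/enamine pair.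

Step 4
Reactants: 6 (R)-5,7-bis(benzyloxy)-2-[3,4-bis(benzyloxy)phenyl]-2H-chromene-3-carbaldehyde
Product: 8 (R)-5,7-bis(benzyloxy)-2-[3,4-bis(benzyloxy)phenyl]chroman-3-one, via enol formate 7 (not isolated)
Conditions: mCPBA (1.1 equiv), NaHCO3, CH2Cl2, 0 °C; aqueous Na2S2O3 wash; then KHCO3 (cat.), MeOH/THF, 0 °C
Reagents that add atoms: meta-chloroperbenzoic acid, O=C(OO)c1cccc(Cl)c1
Why: Baeyer–Villiger oxidation of an α,β-unsaturated aldehyde, in which the donor-substituted alkenyl group migrates in preference to hydride from the Criegee adduct to give enol formate 7, whose mild methanolysis releases the enol that tautomerises by protonation at C4 to the ketone without touching C2.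

Step 5
Reactants: 8 (R)-5,7-bis(benzyloxy)-2-[3,4-bis(benzyloxy)phenyl]chroman-3-one
Product: 9 (2R,3R)-5,7-bis(benzyloxy)-2-[3,4-bis(benzyloxy)phenyl]chroman-3-ol (5,7,3',4'-tetra-O-benzyl-(−)-epicatechin)
Conditions: LiBH(s-Bu)3, LiBr, THF, −78 °C
Reagents that add atoms: none
Why: Diastereoselective ketone reduction with a bulky trialkylborohydride, which delivers hydride so that the new C3 hydroxyl is axial and cis to the equatorial 2-aryl group (2,3-cis), as is established for tetra-O-benzyl flavan-3-ones.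

Step 6
Reactants: 9 tetra-O-benzyl-(−)-epicatechin
Product: 10 (2R,3R)-3,5,7-tris(benzyloxy)-2-[3,4-bis(benzyloxy)phenyl]chromane (penta-O-benzyl-(−)-epicatechin)
Conditions: NaH, BnBr, DMF, 0 °C → rt
Reagents that add atoms: benzyl bromide, BrCc1ccccc1
Why: Williamson etherification of the secondary alkoxide protects O3 so that it cannot compete as a nucleophile in the later substitutions at C4.

Step 7
Reactants: 10 penta-O-benzyl-(−)-epicatechin
Product: 11 (2R,3R,4S)-3,5,7-tris(benzyloxy)-2-[3,4-bis(benzyloxy)phenyl]-4-(2-ethoxyethoxy)chromane (2,3-cis-3,4-trans, 4β ether)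
Conditions: DDQ, 2-ethoxyethanol, CH2Cl2, rt
Reagents that add atoms: 2-ethoxyethanol, CCOCCO
Why: Oxidative benzylic functionalisation in which DDQ abstracts hydride from C4 of the electron-rich ring A and the stabilised cation is captured by the alcohol anti to the axial 3-benzyloxy group, giving the 3,4-trans (4β) ether.

Step 8
Reactants: 11 4β-(2-ethoxyethoxy) ether
Product: 12 (2R,3S,4S)-3,5,7-tris(benzyloxy)-2-[3,4-bis(benzyloxy)phenyl]-4-[(2,6-dimethylphenyl)sulfanyl]chromane (2,3-cis-3,4-trans, 4β sulfide)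
Conditions: 2,6-dimethylbenzenethiol, BF3·OEt2, CH2Cl2, −78 → −30 °C
Reagents that add atoms: 2,6-dimethylbenzenethiol, Cc1cccc(C)c1S
Why: Lewis-acid-mediated SN1 exchange at C4 in which the thiol captures the benzylic cation again anti to the 3-benzyloxy group, giving the 3,4-trans aryl sulfide that stays dormant towards hard, oxophilic activators.

Step 9
Reactants: 11 4β-(2-ethoxyethoxy) ether (electrophile, future top unit); 12 4β sulfide (nucleophile, future middle unit, in excess)
Product: 13 perbenzylated epicatechin-(4β→8)-4β-[(2,6-dimethylphenyl)sulfanyl]epicatechin: upper unit (2R,3R,4R), bonded from its C4 to C8 of the lower unit (2R,3S,4S)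
Conditions: TMSOTf (0.2 equiv), CH2Cl2, −78 °C
Reagents that add atoms: none
Why: Friedel–Crafts-type interflavan coupling in which the oxophilic silyl triflate ionises only the chelating 2-ethoxyethoxy group of 11 and the C4 cation is attacked by the more accessible C8 of 12 anti to the 3-benzyloxy group, setting the 4β (3,4-trans) stereocentre while the aryl sulfide is untouched.

Step 10
Reactants: 14 (+)-epicatechin, (2S,3S)
Product: 15 (2S,3S)-3,5,7-tris(benzyloxy)-2-[3,4-bis(benzyloxy)phenyl]chromane (penta-O-benzyl-(+)-epicatechin)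
Conditions: NaH (5.5 equiv), BnBr (5.5 equiv), DMF, −78 °C → rt
Reagents that add atoms: benzyl bromide, BrCc1ccccc1
Why: Exhaustive Williamson O-benzylation, started cold so that O-alkylation of the phenoxides outruns C-benzylation of ring A and base-induced C2 epimerisation.

Step 11
Reactants: 15 penta-O-benzyl-(+)-epicatechin
Product: 16 (2S,3S,4R)-3,5,7-tris(benzyloxy)-2-[3,4-bis(benzyloxy)phenyl]chroman-4-ol (3,4-trans alcohol)
Conditions: DDQ, H2O, THF/CH2Cl2, rt
Reagents that add atoms: water, O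
Why: DDQ oxidation at C4 as in step 7 with water as the nucleophile gives the benzylic alcohol, whose C4 configuration is unimportant because it is erased in the next step.

Step 12
Reactants: 16 3,4-trans alcohol
Product: 17 (2S,3R)-3,5,7-tris(benzyloxy)-2-[3,4-bis(benzyloxy)phenyl]chroman-4-one (2,3-cis ketone)
Conditions: Dess–Martin periodinane, NaHCO3, CH2Cl2, rt
Reagents that add atoms: none
Why: Dess–Martin oxidation of the benzylic alcohol under buffered, non-basic conditions should give the 2,3-cis ketone without epimerisation at C3.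

Step 13
Reactants: 17 2,3-cis ketone
Product: 18 (2S,3S,4S)-3,5,7-tris(benzyloxy)-2-[3,4-bis(benzyloxy)phenyl]chroman-4-ol (2,3-cis-3,4-cis alcohol)
Conditions: NaBH4, CeCl3·7H2O, MeOH/THF, −78 °C
Reagents that add atoms: none
Why: Luche reduction in which hydride attacks C4 anti to the pseudo-axial 3-benzyloxy group (Felkin–Anh and steric control agree), giving the 3,4-cis alcohol and thus the all-cis lower unit, while the weakly basic medium spares the epimerisable C3.

Step 14
Reactants: 13 dimeric sulfide; 18 all-cis alcohol (2 equiv)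
Product: 19 pentadeca-O-benzyl trimer: upper unit (2R,3R,4R) bonded C4→C8 to the middle unit (2R,3R,4S), whose C4 oxygen is bonded to C4 of the lower unit (2S,3S,4S)
Conditions: I2, Ag2O, 4 Å MS, CH2Cl2, −40 → 0 °C, dark
Reagents that add atoms: none
Why: Thiophile-promoted SN1 etherification analogous to a thioglycoside glycosylation, in which iodonium activation of the sulfide releases the C4 cation of the middle unit, the hydroxyl of 18 captures it anti to the 3-benzyloxy group (4β, 3,4-trans) faster than any arene carbon, and Ag2O takes up HI so that the acid-labile dibenzylic ether survives.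

Step 15
Reactants: 19 pentadeca-O-benzyl trimer
Product: 20 target, CNP0310719.1
Conditions: H2 (1 atm), Pd(OH)2/C, THF/MeOH/H2O, rt
Reagents that add atoms: none
Why: Hydrogenolysis of the fifteen primary benzyl ethers under neutral conditions, whereas the doubly secondary, flanked C4–O–C4 ether and the ring C2–O1 bonds, all hindered benzylic C–O bonds on electron-rich rings, are expected to be cleaved far more slowly.

Compound list
1 | 2,4,6-trihydroxybenzaldehyde | O=Cc1c(O)cc(O)cc1O | starting material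
2 | 4,6-bis(benzyloxy)-2-hydroxybenzaldehyde | O=Cc1c(O)cc(OCc2ccccc2)cc1OCc1ccccc1 | intermediate
3 | 3,4-bis(benzyloxy)benzaldehyde | O=Cc1ccc(OCc2ccccc2)c(OCc2ccccc2)c1 | starting material
4 | (E)-3-[3,4-bis(benzyloxy)phenyl]prop-2-enal | O=C/C=C/c1ccc(OCc2ccccc2)c(OCc2ccccc2)c1 | intermediate
5 | (S)-3-[3,5-bis(benzyloxy)-2-formylphenoxy]-3-[3,4-bis(benzyloxy)phenyl]propanal (present as its enamine with the catalyst) | O=Cc1c(OCc2ccccc2)cc(OCc2ccccc2)cc1O[C@H](c1ccc(OCc2ccccc2)c(OCc2ccccc2)c1)CC=O | intermediate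
6 | (R)-5,7-bis(benzyloxy)-2-[3,4-bis(benzyloxy)phenyl]-2H-chromene-3-carbaldehyde | c1ccccc1COc1cc(OCc3ccccc3)c2c(c1)O[C@H](c1ccc(OCc3ccccc3)c(OCc3ccccc3)c1)C(C=O)=C2 | intermediate
7 | (R)-5,7-bis(benzyloxy)-2-[3,4-bis(benzyloxy)phenyl]-2H-chromen-3-yl formate | c1ccccc1COc1cc(OCc3ccccc3)c2c(c1)O[C@H](c1ccc(OCc3ccccc3)c(OCc3ccccc3)c1)C(OC=O)=C2 | intermediate
8 | (R)-5,7-bis(benzyloxy)-2-[3,4-bis(benzyloxy)phenyl]chroman-3-one | c1ccccc1COc1cc(OCc3ccccc3)c2c(c1)O[C@H](c1ccc(OCc3ccccc3)c(OCc3ccccc3)c1)C(=O)C2 | intermediate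
9 | (2R,3R)-5,7-bis(benzyloxy)-2-[3,4-bis(benzyloxy)phenyl]chroman-3-ol | c1ccccc1COc1cc(OCc3ccccc3)c2c(c1)O[C@H](c1ccc(OCc3ccccc3)c(OCc3ccccc3)c1)[C@H](O)C2 | intermediate
10 | (2R,3R)-3,5,7-tris(benzyloxy)-2-[3,4-bis(benzyloxy)phenyl]chromane | c1ccccc1COc1cc(OCc3ccccc3)c2c(c1)O[C@H](c1ccc(OCc3ccccc3)c(OCc3ccccc3)c1)[C@H](OCc1ccccc1)C2 | intermediate
11 | (2R,3R,4S)-3,5,7-tris(benzyloxy)-2-[3,4-bis(benzyloxy)phenyl]-4-(2-ethoxyethoxy)chromane | c1ccccc1COc1cc(OCc3ccccc3)c2c(c1)O[C@H](c1ccc(OCc3ccccc3)c(OCc3ccccc3)c1)[C@H](OCc1ccccc1)[C@H]2OCCOCC | intermediate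
12 | (2R,3S,4S)-3,5,7-tris(benzyloxy)-2-[3,4-bis(benzyloxy)phenyl]-4-[(2,6-dimethylphenyl)sulfanyl]chromane | c1ccccc1COc1cc(OCc3ccccc3)c2c(c1)O[C@H](c1ccc(OCc3ccccc3)c(OCc3ccccc3)c1)[C@H](OCc1ccccc1)[C@H]2Sc1c(C)cccc1C | intermediate
13 | perbenzylated epicatechin-(4β→8)-4β-[(2,6-dimethylphenyl)sulfanyl]epicatechin | c1ccccc1COc1cc(OCc3ccccc3)c2c(c1)O[C@H](c1ccc(OCc3ccccc3)c(OCc3ccccc3)c1)[C@H](OCc1ccccc1)[C@H]2c1c(OCc3ccccc3)cc(OCc3ccccc3)c2c1O[C@H](c1ccc(OCc3ccccc3)c(OCc3ccccc3)c1)[C@H](OCc1ccccc1)[C@H]2Sc1c(C)cccc1C | intermediate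
14 | (+)-epicatechin, (2S,3S) | Oc1cc(O)c2c(c1)O[C@@H](c1ccc(O)c(O)c1)[C@@H](O)C2 | starting material
15 | (2S,3S)-3,5,7-tris(benzyloxy)-2-[3,4-bis(benzyloxy)phenyl]chromane | C1c2c(OCc3ccccc3)cc(OCc3ccccc3)cc2O[C@@H](c2ccc(OCc3ccccc3)c(OCc3ccccc3)c2)[C@H]1OCc1ccccc1 | intermediate
16 | (2S,3S,4R)-3,5,7-tris(benzyloxy)-2-[3,4-bis(benzyloxy)phenyl]chroman-4-ol | O[C@@H]1c2c(OCc3ccccc3)cc(OCc3ccccc3)cc2O[C@@H](c2ccc(OCc3ccccc3)c(OCc3ccccc3)c2)[C@H]1OCc1ccccc1 | intermediate
17 | (2S,3R)-3,5,7-tris(benzyloxy)-2-[3,4-bis(benzyloxy)phenyl]chroman-4-one | O=C1c2c(OCc3ccccc3)cc(OCc3ccccc3)cc2O[C@@H](c2ccc(OCc3ccccc3)c(OCc3ccccc3)c2)[C@H]1OCc1ccccc1 | intermediate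
18 | (2S,3S,4S)-3,5,7-tris(benzyloxy)-2-[3,4-bis(benzyloxy)phenyl]chroman-4-ol | O[C@H]1c2c(OCc3ccccc3)cc(OCc3ccccc3)cc2O[C@@H](c2ccc(OCc3ccccc3)c(OCc3ccccc3)c2)[C@H]1OCc1ccccc1 | intermediate
19 | pentadeca-O-benzyl derivative of the target (upper 2R,3R,4R; middle 2R,3R,4S; lower 2S,3S,4S) | c1ccccc1COc1cc(OCc3ccccc3)c2c(c1)O[C@H](c1ccc(OCc3ccccc3)c(OCc3ccccc3)c1)[C@H](OCc1ccccc1)[C@H]2c1c(OCc3ccccc3)cc(OCc3ccccc3)c2c1O[C@H](c1ccc(OCc3ccccc3)c(OCc3ccccc3)c1)[C@H](OCc1ccccc1)[C@H]2O[C@H]1c2c(OCc3ccccc3)cc(OCc3ccccc3)cc2O[C@@H](c2ccc(OCc3ccccc3)c(OCc3ccccc3)c2)[C@H]1OCc1ccccc1 | intermediate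
20 | CNP0310719.1: epicatechin-(4β→8)-epicatechin whose C4β oxygen is bonded to C4 of an all-cis (2S,3S,4S) flavan-3,4-diol unit | Oc1cc(O)c2c(c1)O[C@H](c1ccc(O)c(O)c1)[C@H](O)[C@H]2c1c(O)cc(O)c2c1O[C@H](c1ccc(O)c(O)c1)[C@H](O)[C@H]2O[C@H]1c2c(O)cc(O)cc2O[C@@H](c2ccc(O)c(O)c2)[C@H]1O | target

Total step count: 15. Longest linear sequence: 10 steps (steps 1, 3, 4, 5, 6, 7, 8, 9, 14, 15).

Steps most likely to fail

Step 3. The aldol closure onto the hindered, donor-deactivated formyl group may be slower than the retro-oxa-Michael reaction, which would stall conversion or erode the enantioselectivity. The fallback sets out from 4 and 2 and returns to the route at 8. Enal 4 is reduced (NaBH4, MeOH) to cinnamyl alcohol F1 and acylated (ClCO2Me, pyridine) to methyl carbonate F2. Branched-selective allylic etherification of phenol 2 with F2 ([Ir(cod)Cl]2, chiral phosphoramidite ligand of the sense that gives the (S)-ether, base) gives 1-arylallyl aryl ether F3. Wittig methylenation (Ph3P=CH2) of its formyl group gives styrene F4, and ring-closing metathesis with the second-generation Grubbs catalyst closes the same C3–C4 bond as the alkene of flav-3-ene F5. Hydroboration–oxidation (BH3·THF, then NaOH/H2O2) anti to the 2-aryl group gives 2,3-trans alcohol F6, and Dess–Martin oxidation gives ketone 8.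

Step 4. The peracid may epoxidise the electron-rich enol formate or oxidise ring A in competition with the Baeyer–Villiger migration, and the formate cleavage may epimerise C2. The fallback sets out from 6 and returns at 8. Pinnick oxidation (NaClO2, NaH2PO4, 2-methyl-2-butene) gives carboxylic acid F7. Diphenylphosphoryl azide and Et3N give acyl azide F8, which undergoes Curtius rearrangement on warming in toluene to vinyl isocyanate F9. Dilute aqueous HCl in THF at low temperature hydrolyses F9 through the enamine to ketone 8.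

Step 14. The C4 cation may be captured by the nucleophilic ring A carbons C6/C8 of 18 (C-alkylation) instead of its hindered hydroxyl, and the product ether may re-ionise. The fallback sets out from 18 and returns at 20. Alcohol 18 is brominated at C6 and C8 (N-bromosuccinimide, CH2Cl2, −78 °C) to dibromide F10, whose ring A can no longer act as a carbon nucleophile. Coupling of F10 with 13 under the conditions of step 14 gives dibromo ether F11. Hydrogenolysis (H2, Pd(OH)2/C, Et3N, THF/MeOH/H2O) removes both bromine atoms together with the benzyl groups and gives 20.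

Further compounds
F1 | step 3 | (E)-3-[3,4-bis(benzyloxy)phenyl]prop-2-en-1-ol | OC/C=C/c1ccc(OCc2ccccc2)c(OCc2ccccc2)c1
F2 | step 3 | (E)-3-[3,4-bis(benzyloxy)phenyl]allyl methyl carbonate | COC(=O)OC/C=C/c1ccc(OCc2ccccc2)c(OCc2ccccc2)c1
F3 | step 3 | (S)-4,6-bis(benzyloxy)-2-{1-[3,4-bis(benzyloxy)phenyl]allyloxy}benzaldehyde | O=Cc1c(OCc2ccccc2)cc(OCc2ccccc2)cc1O[C@H](c1ccc(OCc2ccccc2)c(OCc2ccccc2)c1)C=C
F4 | step 3 | (S)-1,5-bis(benzyloxy)-3-{1-[3,4-bis(benzyloxy)phenyl]allyloxy}-2-vinylbenzene | C=Cc1c(OCc2ccccc2)cc(OCc2ccccc2)cc1O[C@H](c1ccc(OCc2ccccc2)c(OCc2ccccc2)c1)C=C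
F5 | step 3 | (S)-5,7-bis(benzyloxy)-2-[3,4-bis(benzyloxy)phenyl]-2H-chromene | c1ccccc1COc1cc(OCc3ccccc3)c2c(c1)O[C@H](c1ccc(OCc3ccccc3)c(OCc3ccccc3)c1)C=C2
F6 | step 3 | (2R,3S)-5,7-bis(benzyloxy)-2-[3,4-bis(benzyloxy)phenyl]chroman-3-ol (tetra-O-benzyl-(+)-catechin) | c1ccccc1COc1cc(OCc3ccccc3)c2c(c1)O[C@H](c1ccc(OCc3ccccc3)c(OCc3ccccc3)c1)[C@@H](O)C2
F7 | step 4 | (R)-5,7-bis(benzyloxy)-2-[3,4-bis(benzyloxy)phenyl]-2H-chromene-3-carboxylic acid | c1ccccc1COc1cc(OCc3ccccc3)c2c(c1)O[C@H](c1ccc(OCc3ccccc3)c(OCc3ccccc3)c1)C(C(=O)O)=C2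
F8 | step 4 | (R)-5,7-bis(benzyloxy)-2-[3,4-bis(benzyloxy)phenyl]-2H-chromene-3-carbonyl azide | c1ccccc1COc1cc(OCc3ccccc3)c2c(c1)O[C@H](c1ccc(OCc3ccccc3)c(OCc3ccccc3)c1)C(C(=O)N=[N+]=[N-])=C2
F9 | step 4 | (R)-5,7-bis(benzyloxy)-2-[3,4-bis(benzyloxy)phenyl]-3-isocyanato-2H-chromene | c1ccccc1COc1cc(OCc3ccccc3)c2c(c1)O[C@H](c1ccc(OCc3ccccc3)c(OCc3ccccc3)c1)C(N=C=O)=C2
F10 | step 14 | (2S,3S,4S)-3,5,7-tris(benzyloxy)-2-[3,4-bis(benzyloxy)phenyl]-6,8-dibromochroman-4-ol | O[C@H]1c2c(OCc3ccccc3)c(Br)c(OCc3ccccc3)c(Br)c2O[C@@H](c2ccc(OCc3ccccc3)c(OCc3ccccc3)c2)[C@H]1OCc1ccccc1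
F11 | step 14 | pentadeca-O-benzyl trimer 19 carrying bromine at C6 and C8 of the lower unit | c1ccccc1COc1cc(OCc3ccccc3)c2c(c1)O[C@H](c1ccc(OCc3ccccc3)c(OCc3ccccc3)c1)[C@H](OCc1ccccc1)[C@H]2c1c(OCc3ccccc3)cc(OCc3ccccc3)c2c1O[C@H](c1ccc(OCc3ccccc3)c(OCc3ccccc3)c1)[C@H](OCc1ccccc1)[C@H]2O[C@H]1c2c(OCc3ccccc3)c(Br)c(OCc3ccccc3)c(Br)c2O[C@@H](c2ccc(OCc3ccccc3)c(OCc3ccccc3)c2)[C@H]1OCc1ccccc1
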